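**Retrosynthetic overview**
1. The target is the 5→6 biaryl dimer of (2R,3S)-3,3',4',7,8-pentahydroxyflavan (mesquitol). The biaryl bond between C5 of the lower unit and C6 of the upper unit is cut (Suzuki) back to one common monomer, a perbenzylated flavan-3-ol carrying a C5 triflate, used once as electrophile and once (after detriflation, C6 bromination, borylation) as nucleophile.
2. Both stereocenters of the monomer (C2, C3) come from one reagent-controlled syn hydroboration of an achiral 2-aryl-4H-chromene, itself obtained by double-bond migration from the 2H-chromene.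
3. The 2H-chromene comes in one operation from an aryne and a cinnamaldehyde: the aldehyde C=O adds across the aryne (C4–C4a and O1–C8a formed together), the benzoxete opens to an o-quinone methide, and oxa-6π closure makes O1–C2.
4. Enabling feature: in ring A of the C5-linked unit, the benzylic carbon C4 and the ether oxygen O1 sit on the adjacent ring-fusion carbons C4a and C8a (an ortho C,O pair, the retron of a C=O insertion into an aryne). The next carbon, C5, is the biaryl carbon, so it can carry a triflate that first steers the aryne and then serves as the coupling handle.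
5. Ring order: ring A and ring B (both from one benzaldehyde) → transient oxete → pyran ring (key step) → biaryl bond → global debenzylation.

Key step: step 8

Remark: the biaryl axis carries only one non-hydrogen ortho substituent on each ring and is taken to rotate freely, so no axial descriptor is needed.
Remark: the facial sense of (+)-α-pinene-derived IpcBH2 in step 10 is assigned by analogy with its behaviour toward 1-arylcycloalkenes.

**Step 1**
Reactants: 1 3,4-bis(benzyloxy)benzaldehyde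
Product: 3 3,4-bis(benzyloxy)phenol, via aryl formate 2 (not isolated)
Conditions: mCPBA, CH2Cl2, rt; NaHCO3 wash; then K2CO3 (cat.), MeOH, rt
Reagents that add atoms: 3-chloroperoxybenzoic acid, OOC(=O)c1cccc(Cl)c1
Why: Dakin-type Baeyer–Villiger oxidation, in which the electron-rich aryl group (para benzyloxy) migrates in the Criegee intermediate to give formate 2, which mild methanolysis cleaves to the phenol.

**Step 2**
Reactants: 3 3,4-bis(benzyloxy)phenol
Product: 4 4,5-bis(benzyloxy)-2-hydroxybenzaldehyde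
Conditions: MgCl2, Et3N, (CH2O)n, MeCN, reflux
Reagents that add atoms: paraformaldehyde (as formaldehyde), C=O
Why: Magnesium-mediated ortho-formylation (Casnati–Skattebøl), in which the magnesium phenoxide delivers formaldehyde only ortho to oxygen at the less hindered position and a second formaldehyde oxidises the benzylic alkoxide to the aldehyde.

**Step 3**
Reactants: 4 4,5-bis(benzyloxy)-2-hydroxybenzaldehyde
Product: 5 4,5-bis(benzyloxy)-3-bromo-2-hydroxybenzaldehyde
Conditions: NBS, MeCN, 0 °C to rt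
Reagents that add atoms: N-bromosuccinimide, O=C1CCC(=O)N1Br
Why: Electrophilic aromatic bromination directed by the free phenol, whose para position is blocked, so bromine should enter the remaining ortho position C3 between OH and OBn.

**Step 4**
Reactants: 5 4,5-bis(benzyloxy)-3-bromo-2-hydroxybenzaldehyde
Product: 7 4,5-bis(benzyloxy)-3-bromobenzene-1,2-diol, via aryl formate 6 (not isolated)
Conditions: 30% H2O2 (1.1 equiv), NaOH (aq), THF, 0 °C, argon; then HCl (aq)
Reagents that add atoms: hydrogen peroxide, OO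
Why: Dakin oxidation of a salicylaldehyde (aryl migration to peroxide oxygen, then hydrolysis of formate 6) replaces CHO by OH and gives the catechol whose bromine lies next to one hydroxyl.

**Step 5**
Reactants: 7 4,5-bis(benzyloxy)-3-bromobenzene-1,2-diol
Product: 10 4,5-bis(benzyloxy)-3-(trimethylsilyl)benzene-1,2-diol, via bis-silyl ether 8 (not isolated), via lithium phenolate 9 (not isolated)
Conditions: HMDS, THF, reflux; evaporate; n-BuLi, THF, −78 °C to rt; NH4Cl (aq); K2CO3 (cat.), MeOH, argon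
Reagents that add atoms: hexamethyldisilazane, C[Si](C)(C)N[Si](C)(C)C
Why: Bis-silylation, bromine–lithium exchange and anionic 1,3-silyl O-to-C migration (retro-Brook rearrangement) should place the trimethylsilyl group on the former C–Br carbon, ortho to the oxygen that will later leave as triflate.

**Step 6**
Reactants: 10 4,5-bis(benzyloxy)-3-(trimethylsilyl)benzene-1,2-diol
Product: 11 4,5-bis(benzyloxy)-3-(trimethylsilyl)-1,2-phenylene bis(trifluoromethanesulfonate)
Conditions: Tf2O, pyridine, CH2Cl2, 0 °C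
Reagents that add atoms: trifluoromethanesulfonic anhydride, O=S(=O)(OS(=O)(=O)C(F)(F)F)C(F)(F)F
Why: Standard O-sulfonylation of both phenols gives a Kobayashi-type aryne precursor in which only the C2 triflate is ortho to silicon, so fluoride can produce a single aryne.

**Step 7**
Reactants: 1 3,4-bis(benzyloxy)benzaldehyde
Product: 12 (E)-3-[3,4-bis(benzyloxy)phenyl]prop-2-enal
Conditions: Ph3P=CHCHO, toluene, 80 °C
Reagents that add atoms: (triphenylphosphoranylidene)acetaldehyde, O=CC=P(c1ccccc1)(c1ccccc1)c1ccccc1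
Why: Wittig olefination with a stabilised formyl ylide should give the (E)-enal selectively.

**Step 8**
Reactants: 11 4,5-bis(benzyloxy)-3-(trimethylsilyl)-1,2-phenylene bis(trifluoromethanesulfonate); 12 (E)-3-[3,4-bis(benzyloxy)phenyl]prop-2-enal
Product: 16 rac-7,8-bis(benzyloxy)-2-[3,4-bis(benzyloxy)phenyl]-2H-chromen-5-yl trifluoromethanesulfonate, via aryne 13 (not isolated), via benzoxete 14 (not isolated), via o-quinone methide 15 (not isolated)
Conditions: CsF (3 equiv), 12 (2 equiv), MeCN, rt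
Reagents that add atoms: none
Why: Fluoride removes the silyl group of 11 and the adjacent triflate leaves, giving aryne 13 (C4a≡C8a); the carbonyl oxygen of 12 adds to C8a and the resulting C4a aryl anion collapses onto the oxocarbenium carbon, so C4–C4a and O1–C8a form together in a polar, formal [2+2] cycloaddition that closes the four-membered benzoxete 14. Strain then opens 14 by C4–O1 cleavage (retro-4π) to o-quinone methide 15, and a thermal disrotatory oxa-6π electrocyclisation closes the pyran ring by forming O1–C2 and restores the aromaticity of ring A. The closest known reaction type is the aryne/α,β-unsaturated aldehyde [2+2]–ring-opening–oxa-6π cascade that converts cinnamaldehydes into 2-aryl-2H-chromenes. The step needs regioselectivity (oxygen to C8a, not C4a), which the C5 triflate should secure: it is a stronger σ-acceptor than the C8 benzyl ether, so it polarises the aryne toward attack at the distal carbon C8a and stabilises the developing charge at the adjacent C4a. The same triflate, peri to C4, should force the styryl arm of 15 to point toward O1 (Z geometry at C4a=C4), as the electrocyclisation requires. The new stereocenters (C4 of transient 14, C2 of 16) form without control; C2 is deliberately erased in step 9.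

**Step 9**
Reactants: 16 rac-7,8-bis(benzyloxy)-2-[3,4-bis(benzyloxy)phenyl]-2H-chromen-5-yl trifluoromethanesulfonate
Product: 17 7,8-bis(benzyloxy)-2-[3,4-bis(benzyloxy)phenyl]-4H-chromen-5-yl trifluoromethanesulfonate
Conditions: RuHCl(CO)(PPh3)3 (5 mol %), toluene, 100 °C, argon
Reagents that add atoms: none
Why: Ruthenium hydride-catalysed allyl ether to enol ether isomerisation (hydrometalation of C3=C4, then β-hydride elimination of C2–H) should move the double bond into conjugation with O1 and the 2-aryl ring, the expected thermodynamic sink, and removes the uncontrolled C2 stereocenter.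

**Step 10**
Reactants: 17 7,8-bis(benzyloxy)-2-[3,4-bis(benzyloxy)phenyl]-4H-chromen-5-yl trifluoromethanesulfonate
Product: 19 (2R,3S)-7,8-bis(benzyloxy)-2-[3,4-bis(benzyloxy)phenyl]-3-hydroxy-3,4-dihydro-2H-chromen-5-yl trifluoromethanesulfonate, via isopinocampheylborane adduct 18 (not isolated)
Conditions: (+)-α-pinene-derived IpcBH2, THF, −25 °C; then H2O, 3 M NaOAc (aq), 30% H2O2, 0 °C to rt
Reagents that add atoms: hydrogen peroxide, OO
Why: Brown asymmetric hydroboration–oxidation, in which boron adds to C3 (β to both the enol ether oxygen and the 2-aryl group) and hydrogen to C2 on the same face, making 2-aryl and 3-OH trans, while the isopinocampheyl group selects the alkene face expected to give (2R,3S), and C–B oxidation proceeds with retention.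

**Step 11**
Reactants: 19 (2R,3S)-7,8-bis(benzyloxy)-2-[3,4-bis(benzyloxy)phenyl]-3-hydroxy-3,4-dihydro-2H-chromen-5-yl trifluoromethanesulfonate
Product: 20 (2R,3S)-7,8-bis(benzyloxy)-2-[3,4-bis(benzyloxy)phenyl]-3,4-dihydro-2H-chromen-3-ol
Conditions: Pd(OAc)2 (5 mol %), dppf, HCO2H, Et3N, DMF, 70 °C
Reagents that add atoms: none
Why: Palladium-catalysed formate reduction of an aryl triflate (oxidative addition, formate decarboxylation, reductive elimination) should remove the directing group without touching benzyl ethers or stereocenters.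

**Step 12**
Reactants: 20 (2R,3S)-7,8-bis(benzyloxy)-2-[3,4-bis(benzyloxy)phenyl]-3,4-dihydro-2H-chromen-3-ol
Product: 21 (2R,3S)-7,8-bis(benzyloxy)-2-[3,4-bis(benzyloxy)phenyl]-6-bromo-3,4-dihydro-2H-chromen-3-ol
Conditions: NBS (1.0 equiv), CH2Cl2, −40 to 0 °C
Reagents that add atoms: N-bromosuccinimide, O=C1CCC(=O)N1Br
Why: Electrophilic aromatic bromination should occur at C6, which is para to the ring oxygen O1 and ortho to the C7 ether, whereas C5 is para only to the twisted central C8 ether and ring B has a single para donor.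

**Step 13**
Reactants: 21 (2R,3S)-7,8-bis(benzyloxy)-2-[3,4-bis(benzyloxy)phenyl]-6-bromo-3,4-dihydro-2H-chromen-3-ol
Product: 22 (2R,3S)-7,8-bis(benzyloxy)-2-[3,4-bis(benzyloxy)phenyl]-6-(4,4,5,5-tetramethyl-1,3,2-dioxaborolan-2-yl)-3,4-dihydro-2H-chromen-3-ol
Conditions: B2pin2, PdCl2(dppf) (5 mol %), KOAc, 1,4-dioxane, 85 °C
Reagents that add atoms: bis(pinacolato)diboron, CC1(C)OB(OC1(C)C)B1OC(C)(C)C(C)(C)O1
Why: Miyaura borylation of the aryl bromide, which tolerates the free secondary alcohol and the benzyl ethers.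

**Step 14**
Reactants: 19 (2R,3S)-7,8-bis(benzyloxy)-2-[3,4-bis(benzyloxy)phenyl]-3-hydroxy-3,4-dihydro-2H-chromen-5-yl trifluoromethanesulfonate; 22 (2R,3S)-7,8-bis(benzyloxy)-2-[3,4-bis(benzyloxy)phenyl]-6-(4,4,5,5-tetramethyl-1,3,2-dioxaborolan-2-yl)-3,4-dihydro-2H-chromen-3-ol
Product: 23 (2R,3S)-7,8-bis(benzyloxy)-2-[3,4-bis(benzyloxy)phenyl]-5-{(2R,3S)-7,8-bis(benzyloxy)-2-[3,4-bis(benzyloxy)phenyl]-3-hydroxy-3,4-dihydro-2H-chromen-6-yl}-3,4-dihydro-2H-chromen-3-ol
Conditions: Pd(OAc)2 (5 mol %), SPhos, K3PO4, toluene/H2O, 90 °C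
Reagents that add atoms: none
Why: Suzuki–Miyaura coupling of the C5 aryl triflate with the C6 boronate, using a bulky biaryl phosphine for the ortho-substituted partners, forms the biaryl bond far from the stereocenters.

**Step 15**
Reactants: 23 (2R,3S)-7,8-bis(benzyloxy)-2-[3,4-bis(benzyloxy)phenyl]-5-{(2R,3S)-7,8-bis(benzyloxy)-2-[3,4-bis(benzyloxy)phenyl]-3-hydroxy-3,4-dihydro-2H-chromen-6-yl}-3,4-dihydro-2H-chromen-3-ol
Product: 24 (2R,3S)-2-(3,4-dihydroxyphenyl)-5-[(2R,3S)-2-(3,4-dihydroxyphenyl)-3,7,8-trihydroxy-3,4-dihydro-2H-chromen-6-yl]-3,4-dihydro-2H-chromene-3,7,8-triol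
Conditions: H2 (1 atm), Pd(OH)2/C, THF/MeOH, rt; work-up under argon
Reagents that add atoms: none
Why: Catalytic hydrogenolysis of all eight benzyl ethers under neutral conditions should leave the cyclic benzylic C2–O1 bonds and the four stereocenters intact.

**Compound list**
1 | 3,4-bis(benzyloxy)benzaldehyde | O=Cc1ccc(OCc2ccccc2)c(OCc2ccccc2)c1 | starting material
2 | 3,4-bis(benzyloxy)phenyl formate | O=COc1ccc(OCc2ccccc2)c(OCc2ccccc2)c1 | intermediate
3 | 3,4-bis(benzyloxy)phenol | Oc1ccc(OCc2ccccc2)c(OCc2ccccc2)c1 | intermediate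
4 | 4,5-bis(benzyloxy)-2-hydroxybenzaldehyde | O=Cc1cc(OCc2ccccc2)c(OCc2ccccc2)cc1O | intermediate
5 | 4,5-bis(benzyloxy)-3-bromo-2-hydroxybenzaldehyde | O=Cc1cc(OCc2ccccc2)c(OCc2ccccc2)c(Br)c1O | intermediate
6 | 4,5-bis(benzyloxy)-3-bromo-2-hydroxyphenyl formate | O=COc1cc(OCc2ccccc2)c(OCc2ccccc2)c(Br)c1O | intermediate
7 | 4,5-bis(benzyloxy)-3-bromobenzene-1,2-diol | Oc1cc(OCc2ccccc2)c(OCc2ccccc2)c(Br)c1O | intermediate
8 | 1,2-bis(benzyloxy)-3-bromo-4,5-bis(trimethylsilyloxy)benzene | C[Si](C)(C)Oc1cc(OCc2ccccc2)c(OCc2ccccc2)c(Br)c1O[Si](C)(C)C | intermediate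
9 | lithium 3,4-bis(benzyloxy)-2-(trimethylsilyl)-6-(trimethylsilyloxy)phenolate | [Li+].[O-]c1c(O[Si](C)(C)C)cc(OCc2ccccc2)c(OCc2ccccc2)c1[Si](C)(C)C | intermediate
10 | 4,5-bis(benzyloxy)-3-(trimethylsilyl)benzene-1,2-diol | Oc1cc(OCc2ccccc2)c(OCc2ccccc2)c([Si](C)(C)C)c1O | intermediate
11 | 4,5-bis(benzyloxy)-3-(trimethylsilyl)-1,2-phenylene bis(trifluoromethanesulfonate) | FC(F)(F)S(=O)(=O)Oc1cc(OCc2ccccc2)c(OCc2ccccc2)c([Si](C)(C)C)c1OS(=O)(=O)C(F)(F)F | intermediate
12 | (E)-3-[3,4-bis(benzyloxy)phenyl]prop-2-enal | O=C/C=C/c1ccc(OCc2ccccc2)c(OCc2ccccc2)c1 | intermediate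
13 | 3,4-bis(benzyloxy)-6-(trifluoromethanesulfonyloxy)benzyne | FC(F)(F)S(=O)(=O)OC1=CC(OCc2ccccc2)=C(OCc2ccccc2)C#C1 | intermediate
14 | rac-5,6-bis(benzyloxy)-2-{(E)-2-[3,4-bis(benzyloxy)phenyl]ethenyl}-2H-benzoxet-3-yl trifluoromethanesulfonate | FC(F)(F)S(=O)(=O)Oc1cc(OCc2ccccc2)c(OCc2ccccc2)c2OC(/C=C/c3ccc(OCc4ccccc4)c(OCc4ccccc4)c3)c12 | intermediate
15 | (6Z)-2,3-bis(benzyloxy)-6-{(E)-3-[3,4-bis(benzyloxy)phenyl]prop-2-en-1-ylidene}-5-(trifluoromethanesulfonyloxy)cyclohexa-2,4-dien-1-one | O=C1C(OCc2ccccc2)=C(OCc2ccccc2)C=C(OS(=O)(=O)C(F)(F)F)/C1=C/C=C/c1ccc(OCc2ccccc2)c(OCc2ccccc2)c1 | intermediate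
16 | rac-7,8-bis(benzyloxy)-2-[3,4-bis(benzyloxy)phenyl]-2H-chromen-5-yl trifluoromethanesulfonate | FC(F)(F)S(=O)(=O)Oc1cc(OCc2ccccc2)c(OCc2ccccc2)c2OC(c3ccc(OCc4ccccc4)c(OCc4ccccc4)c3)C=Cc12 | intermediate
17 | 7,8-bis(benzyloxy)-2-[3,4-bis(benzyloxy)phenyl]-4H-chromen-5-yl trifluoromethanesulfonate | FC(F)(F)S(=O)(=O)Oc1cc(OCc2ccccc2)c(OCc2ccccc2)c2OC(c3ccc(OCc4ccccc4)c(OCc4ccccc4)c3)=CCc12 | intermediate
18 | isopinocampheyl(2,3-trans-flavan-3-yl)borane adduct of 17 (same C2/C3 geometry as 19) | FC(F)(F)S(=O)(=O)Oc1cc(OCc2ccccc2)c(OCc2ccccc2)c2c1C[C@H](B[C@@H]1C[C@@H]3C[C@H]([C@H]1C)C3(C)C)[C@@H](c1ccc(OCc3ccccc3)c(OCc3ccccc3)c1)O2 | intermediate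
19 | (2R,3S)-7,8-bis(benzyloxy)-2-[3,4-bis(benzyloxy)phenyl]-3-hydroxy-3,4-dihydro-2H-chromen-5-yl trifluoromethanesulfonate | FC(F)(F)S(=O)(=O)Oc1cc(OCc2ccccc2)c(OCc2ccccc2)c2c1C[C@H](O)[C@@H](c1ccc(OCc3ccccc3)c(OCc3ccccc3)c1)O2 | intermediate
20 | (2R,3S)-7,8-bis(benzyloxy)-2-[3,4-bis(benzyloxy)phenyl]-3,4-dihydro-2H-chromen-3-ol | c1cc(OCc2ccccc2)c(OCc2ccccc2)c2c1C[C@H](O)[C@@H](c1ccc(OCc3ccccc3)c(OCc3ccccc3)c1)O2 | intermediate
21 | (2R,3S)-7,8-bis(benzyloxy)-2-[3,4-bis(benzyloxy)phenyl]-6-bromo-3,4-dihydro-2H-chromen-3-ol | c1c(Br)c(OCc2ccccc2)c(OCc2ccccc2)c2c1C[C@H](O)[C@@H](c1ccc(OCc3ccccc3)c(OCc3ccccc3)c1)O2 | intermediate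
22 | (2R,3S)-7,8-bis(benzyloxy)-2-[3,4-bis(benzyloxy)phenyl]-6-(4,4,5,5-tetramethyl-1,3,2-dioxaborolan-2-yl)-3,4-dihydro-2H-chromen-3-ol | c1c(B3OC(C)(C)C(C)(C)O3)c(OCc2ccccc2)c(OCc2ccccc2)c2c1C[C@H](O)[C@@H](c1ccc(OCc3ccccc3)c(OCc3ccccc3)c1)O2 | intermediate
23 | octa-O-benzyl ether of the target (all eight phenolic OH as OBn) | O(Cc1ccccc1)c1ccc([C@H]2Oc3c(cc(-c4cc(OCc5ccccc5)c(OCc5ccccc5)c5c4C[C@H](O)[C@@H](c4ccc(OCc6ccccc6)c(OCc6ccccc6)c4)O5)c(OCc4ccccc4)c3OCc3ccccc3)C[C@@H]2O)cc1OCc1ccccc1 | intermediate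
24 | (2R,3S)-2-(3,4-dihydroxyphenyl)-5-[(2R,3S)-2-(3,4-dihydroxyphenyl)-3,7,8-trihydroxy-3,4-dihydro-2H-chromen-6-yl]-3,4-dihydro-2H-chromene-3,7,8-triol | Oc1ccc([C@H]2Oc3c(cc(-c4cc(O)c(O)c5c4C[C@H](O)[C@@H](c4ccc(O)c(O)c4)O5)c(O)c3O)C[C@@H]2O)cc1O | target

**Totals**
Total step count: 15.
Longest linear sequence: 14 steps (steps 1–6, then 8–15).

**Steps most likely to fail**

Step 8. The carbonyl oxygen may add to the wrong aryne terminus (C4a instead of C8a) if the C8 benzyloxy group polarises the aryne about as strongly as the C5 triflate, giving the isomeric chromene or a mixture. The fallback avoids the aryne and makes O1 a phenol oxygen from the start; it sets out from enal 12. Commercial 5-bromo-2,3-dihydroxybenzaldehyde is benzylated (BnBr, K2CO3, DMF) to 2,3-bis(benzyloxy)-5-bromobenzaldehyde F1. Dakin-type oxidation (mCPBA; then K2CO3, MeOH) converts it through 2,3-bis(benzyloxy)-5-bromophenyl formate F2 into 2,3-bis(benzyloxy)-5-bromophenol F3. F3 has a single free ortho position and is condensed there with 12 (PhB(OH)2, propionic acid, toluene, reflux with water removal; ortho-specific phenol–enal chromenylation) to rac-7,8-bis(benzyloxy)-2-[3,4-bis(benzyloxy)phenyl]-5-bromo-2H-chromene F4. F4 is carried through the conditions of steps 9 and 10: the 4H-chromene isomer F5, its isopinocampheylborane adduct F6, and (2R,3S)-7,8-bis(benzyloxy)-2-[3,4-bis(benzyloxy)phenyl]-5-bromo-3,4-dihydro-2H-chromen-3-ol F7. F7 then takes the place of 19: hydrodebromination under the Pd(OAc)2/dppf/HCO2H/Et3N conditions of step 11 returns to the route at 20, and Suzuki coupling of F7 with 22 under the step 14 conditions returns to it at 23.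

Step 9. The double-bond migration may stall, either because the ruthenium hydride inserts only reversibly at the benzylic C4 without reaching the hindered tertiary C2–H, or because the equilibrium is less favourable than expected, and the chromene may decompose on prolonged heating. The fallback is a two-step redox isomerisation that sets out from 16 and returns at 17. Hydride abstraction from C2 with Ph3CBF4 (CH2Cl2, 0 °C) gives 7,8-bis(benzyloxy)-2-[3,4-bis(benzyloxy)phenyl]-5-(trifluoromethanesulfonyloxy)chromenylium tetrafluoroborate F8. NaBH4 (MeCN/THF, −40 °C) then delivers hydride to the less hindered C4 of this flavylium ion to give 17.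

Step 10. The chiral borane may discriminate the two faces of the enol ether poorly, or in the opposite sense to the carbocyclic analogy, giving low enantiomeric purity. The fallback sets out from 17 and returns at 19. Racemic hydroboration–oxidation (BH3·SMe2, THF; then NaOAc, H2O2) gives the 2,3-trans alcohol as 19 together with its (2S,3R) enantiomer F9. A lipase-catalysed kinetic resolution (Burkholderia cepacia lipase, vinyl acetate, MTBE) is expected to acetylate the (3R) enantiomer to (2S,3R) acetate F10 and leave 19, which is separated by chromatography.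

**Further compounds**
F1 | step 8 | 2,3-bis(benzyloxy)-5-bromobenzaldehyde | O=Cc1cc(Br)cc(OCc2ccccc2)c1OCc1ccccc1
F2 | step 8 | 2,3-bis(benzyloxy)-5-bromophenyl formate | O=COc1cc(Br)cc(OCc2ccccc2)c1OCc1ccccc1
F3 | step 8 | 2,3-bis(benzyloxy)-5-bromophenol | Oc1cc(Br)cc(OCc2ccccc2)c1OCc1ccccc1
F4 | step 8 | rac-7,8-bis(benzyloxy)-2-[3,4-bis(benzyloxy)phenyl]-5-bromo-2H-chromene | Brc1cc(OCc2ccccc2)c(OCc2ccccc2)c2OC(c3ccc(OCc4ccccc4)c(OCc4ccccc4)c3)C=Cc12
F5 | step 8 | 7,8-bis(benzyloxy)-2-[3,4-bis(benzyloxy)phenyl]-5-bromo-4H-chromene | Brc1cc(OCc2ccccc2)c(OCc2ccccc2)c2OC(c3ccc(OCc4ccccc4)c(OCc4ccccc4)c3)=CCc12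
F6 | step 8 | isopinocampheyl(2,3-trans-flavan-3-yl)borane adduct of F5 | Brc1cc(OCc2ccccc2)c(OCc2ccccc2)c2c1C[C@H](B[C@@H]1C[C@@H]3C[C@H]([C@H]1C)C3(C)C)[C@@H](c1ccc(OCc3ccccc3)c(OCc3ccccc3)c1)O2
F7 | step 8 | (2R,3S)-7,8-bis(benzyloxy)-2-[3,4-bis(benzyloxy)phenyl]-5-bromo-3,4-dihydro-2H-chromen-3-ol | Brc1cc(OCc2ccccc2)c(OCc2ccccc2)c2c1C[C@H](O)[C@@H](c1ccc(OCc3ccccc3)c(OCc3ccccc3)c1)O2
F8 | step 9 | 7,8-bis(benzyloxy)-2-[3,4-bis(benzyloxy)phenyl]-5-(trifluoromethanesulfonyloxy)chromenylium tetrafluoroborate | FC(F)(F)S(=O)(=O)Oc1cc(OCc2ccccc2)c(OCc2ccccc2)c2[o+]c(-c3ccc(OCc4ccccc4)c(OCc4ccccc4)c3)ccc12.F[B-](F)(F)F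
F9 | step 10 | (2S,3R)-7,8-bis(benzyloxy)-2-[3,4-bis(benzyloxy)phenyl]-3-hydroxy-3,4-dihydro-2H-chromen-5-yl trifluoromethanesulfonate | FC(F)(F)S(=O)(=O)Oc1cc(OCc2ccccc2)c(OCc2ccccc2)c2c1C[C@@H](O)[C@H](c1ccc(OCc3ccccc3)c(OCc3ccccc3)c1)O2
F10 | step 10 | (2S,3R)-3-acetoxy-7,8-bis(benzyloxy)-2-[3,4-bis(benzyloxy)phenyl]-3,4-dihydro-2H-chromen-5-yl trifluoromethanesulfonate | FC(F)(F)S(=O)(=O)Oc1cc(OCc2ccccc2)c(OCc2ccccc2)c2c1C[C@@H](OC(C)=O)[C@H](c1ccc(OCc3ccccc3)c(OCc3ccccc3)c1)O2
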